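**Plan**

- Retrosynthesis: the three O‑benzyl bonds (O3, O5, ring D phenol) are cut first, then O1–C8a of ring C, then the C2–C3 bond (aroylation of a ketone), the C5–O bond, the C4–C4a bond and last the C8–CH(CH3) bond.
- Forward: ring A is bought as 2‑bromo‑3,5‑difluoroanisole, so the C7 methoxy group is in place and only two fluorides need to be told apart. Ring D is joined through the side chain, the C4 ketone enters between the two fluorines, benzyloxide takes the open fluoride (C5), ring B arrives by C‑aroylation, and ring C closes last.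
- Enabling feature: in ring A the oxygens at C5 and C8a both stand ortho to the C4 carbonyl, so each can arrive by displacement of fluoride. The crowded C8a fluoride, next to the C8 side chain, is kept for the intramolecular enolate attack that makes O1–C8a.
- Stereochemistry: the single stereocentre (R, the methine on C8) is set by ligand‑controlled hydrocupration in step 1 and is not touched afterwards.

Key step: step 5

Assumption: the DTBM‑SEGPHOS antipode that leads to the (R) centre is fixed by a pilot run of step 1; both antipodes are commercial.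

**Step 1**
Reactants: 1 2‑bromo‑3,5‑difluoroanisole; 2 4‑benzyloxystyrene
Product: 3 2‑[(1R)‑1‑(4‑benzyloxyphenyl)ethyl]‑1,5‑difluoro‑3‑methoxybenzene
Conditions: Cu(OAc)2 (cat.), (R)‑ or (S)‑DTBM‑SEGPHOS (antipode giving (R)‑3), [Pd(cinnamyl)Cl]2 (cat.), BrettPhos, Ph2MeSiH, NaOSiMe3, THF, rt
Reagents that add atoms: none
Why: CuH/Pd dual‑catalytic asymmetric hydroarylation of a vinylarene, in which enantioselective Markovnikov hydrocupration of 2 sets the benzylic centre under ligand control and stereospecific transfer to the arylpalladium bromide from 1 followed by reductive elimination should form the C8–CH(CH3) bond.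

**Step 2**
Reactants: 3; 4 2‑(benzyloxy)‑N‑methoxy‑N‑methylacetamide
Product: 7 2‑(benzyloxy)‑1‑{3‑[(1R)‑1‑(4‑benzyloxyphenyl)ethyl]‑2,6‑difluoro‑4‑methoxyphenyl}ethan‑1‑one, via aryllithium 5 (not isolated), via tetrahedral lithium adduct 6 (not isolated)
Conditions: LiN(i‑Pr)2, THF, −78 °C; then 4, −78 °C; then 1 M HCl, −78 °C to rt
Reagents that add atoms: none
Why: Directed ortho‑lithiation followed by Weinreb ketone synthesis, in which the ring C–H flanked by two fluorines is by far the most acidic site, so the aryllithium should form there at −78 °C without benzyne formation or deprotonation of the diarylmethine, and the chelated adduct with 4 prevents over‑addition.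

**Step 3**
Reactants: 7
Product: 8 2‑(benzyloxy)‑1‑{6‑(benzyloxy)‑3‑[(1R)‑1‑(4‑benzyloxyphenyl)ethyl]‑2‑fluoro‑4‑methoxyphenyl}ethan‑1‑one
Conditions: PhCH2OH (5 equiv), NaH (1.1 equiv), THF, 0 °C; then 7, 0 °C to rt
Reagents that add atoms: benzyl alcohol, OCc1ccccc1
Why: Nucleophilic aromatic substitution (addition–elimination) ortho to an aryl ketone, in which both fluorides are activated but the one at the future C8a is screened by the neighbouring 1‑arylethyl group, so the sodium alkoxide should enter at the open position (future C5), the excess alcohol keeping the ketone from resting as its enolate and the new alkoxy group slowing a second displacement.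

**Step 4**
Reactants: 8; 9 4‑methoxybenzoyl chloride
Product: 10 2‑(benzyloxy)‑1‑{6‑(benzyloxy)‑3‑[(1R)‑1‑(4‑benzyloxyphenyl)ethyl]‑2‑fluoro‑4‑methoxyphenyl}‑3‑(4‑methoxyphenyl)propane‑1,3‑dione (both C2 epimers)
Conditions: MgBr2·OEt2, i‑Pr2NEt, CH2Cl2, rt; then aq HCl
Reagents that add atoms: none
Why: Soft enolisation of the α‑alkoxy ketone gives a chelated magnesium enolate that should be acylated on carbon by the acid chloride (direct Claisen‑type C‑acylation to a 1,3‑diketone), and the epimer mixture at C2 is of no consequence because that carbon becomes sp2 in step 5.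

**Step 5**
Reactants: 10
Product: 12 3,5‑bis(benzyloxy)‑8‑[(1R)‑1‑(4‑benzyloxyphenyl)ethyl]‑7‑methoxy‑2‑(4‑methoxyphenyl)‑4H‑chromen‑4‑one, via potassium enolate 11 (not isolated)
Conditions: K2CO3, DMF, 80 °C
Reagents that add atoms: none
Why: K2CO3 removes the acidic C2–H of the diketone to give enolate 11, whose oxygen on the ring B side adds to C8a to form an anionic sigma adduct stabilised by the ortho C4 carbonyl, and loss of fluoride then gives the O1–C8a bond (addition–elimination nucleophilic aromatic substitution). The closest known reaction type is the base‑mediated cyclisation of 1‑(2‑fluoroaryl)‑1,3‑diketones to chromones and flavones, and the analogous nitrogen closures that give 8‑substituted 4‑quinolones indicate that a substituent next to the displaced fluoride is tolerated. Ring C closes as a six‑membered ring by attack of oxygen on an sp2 ring carbon, formally 6‑endo‑trig with respect to the C4a=C8a bond that carries the charge to the C4 carbonyl (6‑exo‑trig if C8=C8a is counted), and either mode is favoured. No stereocentre is formed: the epimeric diketone carbon becomes sp2 C3, and the (R) methine on C8 is far too weakly acidic for carbonate. The step needs site and chemoselectivity, and the substrate secures both: C8a carries the only fluoride left because C5 already bears its benzyloxy group, both alkoxy groups are meta to C8a and do not deactivate it by resonance, and attack through the enolate carbon or the other oxygen would give a strained four‑membered ring.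

**Step 6**
Reactants: 12
Product: 13 3,5‑dihydroxy‑8‑[(1R)‑1‑(4‑hydroxyphenyl)ethyl]‑7‑methoxy‑2‑(4‑methoxyphenyl)‑4H‑chromen‑4‑one
Conditions: H2 (1 atm), 10% Pd/C, EtOAc–MeOH, rt
Reagents that add atoms: none
Why: Hydrogenolysis of the three benzyl ethers over palladium on carbon should free O3, O5 and the ring D phenol while the methyl ethers, the flavonol enone and the all‑carbon stereocentre (no C–O bond to cleave) stay intact.

**Compound list**

1 | 2‑bromo‑3,5‑difluoroanisole (2‑bromo‑1,5‑difluoro‑3‑methoxybenzene) | COc1cc(F)cc(F)c1Br | starting material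
2 | 4‑benzyloxystyrene (1‑(benzyloxy)‑4‑ethenylbenzene) | C=Cc1ccc(OCc2ccccc2)cc1 | starting material
3 | 2‑[(1R)‑1‑(4‑benzyloxyphenyl)ethyl]‑1,5‑difluoro‑3‑methoxybenzene | COc1cc(F)cc(F)c1[C@H](C)c1ccc(OCc2ccccc2)cc1 | intermediate
4 | 2‑(benzyloxy)‑N‑methoxy‑N‑methylacetamide | CON(C)C(=O)COCc1ccccc1 | starting material
5 | {3‑[(1R)‑1‑(4‑benzyloxyphenyl)ethyl]‑2,6‑difluoro‑4‑methoxyphenyl}lithium | [Li]c1c(F)cc(OC)c([C@H](C)c2ccc(OCc3ccccc3)cc2)c1F | intermediate
6 | lithium 2‑(benzyloxy)‑1‑{3‑[(1R)‑1‑(4‑benzyloxyphenyl)ethyl]‑2,6‑difluoro‑4‑methoxyphenyl}‑1‑[methoxy(methyl)amino]ethan‑1‑olate (both configurations at C1) | [Li]OC(COCc1ccccc1)(N(C)OC)c1c(F)cc(OC)c([C@H](C)c2ccc(OCc3ccccc3)cc2)c1F | intermediate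
7 | 2‑(benzyloxy)‑1‑{3‑[(1R)‑1‑(4‑benzyloxyphenyl)ethyl]‑2,6‑difluoro‑4‑methoxyphenyl}ethan‑1‑one | COc1cc(F)c(C(=O)COCc2ccccc2)c(F)c1[C@H](C)c1ccc(OCc2ccccc2)cc1 | intermediate
8 | 2‑(benzyloxy)‑1‑{6‑(benzyloxy)‑3‑[(1R)‑1‑(4‑benzyloxyphenyl)ethyl]‑2‑fluoro‑4‑methoxyphenyl}ethan‑1‑one | COc1cc(OCc2ccccc2)c(C(=O)COCc2ccccc2)c(F)c1[C@H](C)c1ccc(OCc2ccccc2)cc1 | intermediate
9 | 4‑methoxybenzoyl chloride | COc1ccc(C(=O)Cl)cc1 | starting material
10 | 2‑(benzyloxy)‑1‑{6‑(benzyloxy)‑3‑[(1R)‑1‑(4‑benzyloxyphenyl)ethyl]‑2‑fluoro‑4‑methoxyphenyl}‑3‑(4‑methoxyphenyl)propane‑1,3‑dione (both C2 epimers) | COc1ccc(C(=O)C(OCc2ccccc2)C(=O)c2c(F)c([C@H](C)c3ccc(OCc4ccccc4)cc3)c(OC)cc2OCc2ccccc2)cc1 | intermediate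
11 | potassium enolate of 10 (one localisation drawn, double‑bond geometry not fixed) | COc1ccc(C([O-])=C(OCc2ccccc2)C(=O)c2c(F)c([C@H](C)c3ccc(OCc4ccccc4)cc3)c(OC)cc2OCc2ccccc2)cc1.[K+] | intermediate
12 | 3,5‑bis(benzyloxy)‑8‑[(1R)‑1‑(4‑benzyloxyphenyl)ethyl]‑7‑methoxy‑2‑(4‑methoxyphenyl)‑4H‑chromen‑4‑one | COc1ccc(-c2oc3c([C@H](C)c4ccc(OCc5ccccc5)cc4)c(OC)cc(OCc4ccccc4)c3c(=O)c2OCc2ccccc2)cc1 | intermediate
13 | 3,5‑dihydroxy‑8‑[(1R)‑1‑(4‑hydroxyphenyl)ethyl]‑7‑methoxy‑2‑(4‑methoxyphenyl)‑4H‑chromen‑4‑one | COc1ccc(-c2oc3c([C@H](C)c4ccc(O)cc4)c(OC)cc(O)c3c(=O)c2O)cc1 | target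

**Totals**

Total step count: 6. Longest linear sequence: 6 steps (1 or 2 to 13).

**Steps most likely to fail**

Risk 1, step 1. The secondary benzylcopper may transfer slowly to a palladium centre crowded by the ortho fluorine and ortho methoxy group, so that hydrodebromination of 1 and simple reduction of 2 outrun coupling, or enantioselectivity erodes. The fallback replaces hydroarylation by enantioselective alkene hydrogenation and sets out from 1. Bromine–lithium exchange (n‑BuLi, THF, −78 °C) should give (2,4‑difluoro‑6‑methoxyphenyl)lithium F1. Addition of this to commercial 1‑[4‑(benzyloxy)phenyl]ethan‑1‑one should give 1‑[4‑(benzyloxy)phenyl]‑1‑(2,4‑difluoro‑6‑methoxyphenyl)ethan‑1‑ol F2. Acid‑catalysed dehydration (TsOH, toluene, 60 °C) should give 1‑(benzyloxy)‑4‑[1‑(2,4‑difluoro‑6‑methoxyphenyl)ethenyl]benzene F3. Hydrogenation with a chiral iridium N,P complex, [Ir(cod)(tBu‑PHOX)][B(3,5‑(CF3)2C6H3)4] (ligand antipode chosen for the (R) centre), H2, CH2Cl2, should then differentiate the two aryl groups because the 2,6‑disubstituted ring is twisted out of the alkene plane. The fallback comes back to the route at 3.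

Risk 2, step 3. The alkoxide may deprotonate the α‑benzyloxy ketone; the resulting enolate makes ring A electron‑rich, which stalls the displacement and opens self‑condensation. The fallback carries out the displacement on a non‑enolisable aldehyde and sets out from aryllithium 5, generated as in step 2. Quenching with DMF should give 3‑[(1R)‑1‑(4‑benzyloxyphenyl)ethyl]‑2,6‑difluoro‑4‑methoxybenzaldehyde F4. NaOCH2Ph in THF should then displace the open ortho fluoride, by the same steric argument, to give 6‑(benzyloxy)‑3‑[(1R)‑1‑(4‑benzyloxyphenyl)ethyl]‑2‑fluoro‑4‑methoxybenzaldehyde F5. Addition of LiCH2OCH2Ph (from Bu3SnCH2OCH2Ph and n‑BuLi, THF, −78 °C) should give 2‑(benzyloxy)‑1‑{6‑(benzyloxy)‑3‑[(1R)‑1‑(4‑benzyloxyphenyl)ethyl]‑2‑fluoro‑4‑methoxyphenyl}ethan‑1‑ol F6. Oxidation with Dess–Martin periodinane comes back to the route at 8.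

Risk 3, step 5. The delocalised diketone enolate is a weak nucleophile and lowers the acceptor strength of the C4 carbonyl, and C8a is flanked by the 1‑arylethyl group, so closure may be slow enough for retro‑Claisen cleavage of the diketone to take over. The fallback forms the same O1–C8a bond at a lower oxidation level, with a localised alkoxide and a neutral ketone as activator, and sets out from 8. Aldol addition of its lithium enolate (LiN(SiMe3)2, THF, −78 °C) to 4‑methoxybenzaldehyde should give 2‑(benzyloxy)‑1‑{6‑(benzyloxy)‑3‑[(1R)‑1‑(4‑benzyloxyphenyl)ethyl]‑2‑fluoro‑4‑methoxyphenyl}‑3‑hydroxy‑3‑(4‑methoxyphenyl)propan‑1‑one F7. Its sodium alkoxide (NaH, THF–DMF, 0 °C to rt) should displace the C8a fluoride to give 3,5‑bis(benzyloxy)‑8‑[(1R)‑1‑(4‑benzyloxyphenyl)ethyl]‑7‑methoxy‑2‑(4‑methoxyphenyl)‑2,3‑dihydro‑4H‑chromen‑4‑one F8. The new centres at C2 and C3 are erased by dehydrogenation (I2 cat., DMSO, 100 °C), which comes back to the route at 12.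

**Further compounds**

F1 | step 1 | (2,4‑difluoro‑6‑methoxyphenyl)lithium | [Li]c1c(F)cc(F)cc1OC
F2 | step 1 | 1‑[4‑(benzyloxy)phenyl]‑1‑(2,4‑difluoro‑6‑methoxyphenyl)ethan‑1‑ol (racemic) | COc1cc(F)cc(F)c1C(C)(O)c1ccc(OCc2ccccc2)cc1
F3 | step 1 | 1‑(benzyloxy)‑4‑[1‑(2,4‑difluoro‑6‑methoxyphenyl)ethenyl]benzene | COc1cc(F)cc(F)c1C(=C)c1ccc(OCc2ccccc2)cc1
F4 | step 3 | 3‑[(1R)‑1‑(4‑benzyloxyphenyl)ethyl]‑2,6‑difluoro‑4‑methoxybenzaldehyde | COc1cc(F)c(C=O)c(F)c1[C@H](C)c1ccc(OCc2ccccc2)cc1
F5 | step 3 | 6‑(benzyloxy)‑3‑[(1R)‑1‑(4‑benzyloxyphenyl)ethyl]‑2‑fluoro‑4‑methoxybenzaldehyde | COc1cc(OCc2ccccc2)c(C=O)c(F)c1[C@H](C)c1ccc(OCc2ccccc2)cc1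
F6 | step 3 | 2‑(benzyloxy)‑1‑{6‑(benzyloxy)‑3‑[(1R)‑1‑(4‑benzyloxyphenyl)ethyl]‑2‑fluoro‑4‑methoxyphenyl}ethan‑1‑ol (both carbinol epimers) | COc1cc(OCc2ccccc2)c(C(O)COCc2ccccc2)c(F)c1[C@H](C)c1ccc(OCc2ccccc2)cc1
F7 | step 5 | 2‑(benzyloxy)‑1‑{6‑(benzyloxy)‑3‑[(1R)‑1‑(4‑benzyloxyphenyl)ethyl]‑2‑fluoro‑4‑methoxyphenyl}‑3‑hydroxy‑3‑(4‑methoxyphenyl)propan‑1‑one (diastereomer mixture at C2 and C3) | COc1ccc(C(O)C(OCc2ccccc2)C(=O)c2c(F)c([C@H](C)c3ccc(OCc4ccccc4)cc3)c(OC)cc2OCc2ccccc2)cc1
F8 | step 5 | 3,5‑bis(benzyloxy)‑8‑[(1R)‑1‑(4‑benzyloxyphenyl)ethyl]‑7‑methoxy‑2‑(4‑methoxyphenyl)‑2,3‑dihydro‑4H‑chromen‑4‑one (diastereomer mixture at C2 and C3) | COc1ccc(C2Oc3c([C@H](C)c4ccc(OCc5ccccc5)cc4)c(OC)cc(OCc4ccccc4)c3C(=O)C2OCc2ccccc2)cc1
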